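At early times the reaction phase of this flask holds starting material, while the reagent is charged to the second phase and has to cross before anything forms.

    starting material + reagent in the reaction phase → target (k1 = 0.013 M⁻¹ s⁻¹)
    reagent in the reaction phase ⇌ reagent in the second phase, rate k2*([reagent in the reaction phase] - [reagent in the second phase]/K2) per volume of the first phase (K2 = 1.6, k2 = 0.0055 s⁻¹)
    target → decomposed product (k3 = 0.0016 s⁻¹)
    target ⇌ isomer of the product (K4 = 1.4, k4 = 0.0045 s⁻¹)
    target ⇌ product in the second phase, rate k5*([target] - [product in the second phase]/K5) per volume of the first phase (K5 = 1.7, k5 = 0.0024 s⁻¹)

starting material 0.50 M; reagent in the second phase 0.700 equiv; time 25 min; volume of the second phase over the first 1.0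

- target is meant together with its product in the second phase
- in the second phase: reagent in the second phase, product in the second phase; everything else is in the first
- charges count per volume of the first phase; a concentration in a rate is the amount of a species over the volume of its own phase; every rate counts per litre of the first phase
- run time (flask): 25 min

- how much target and product in the second phase together there is at 25 min, in percent of the starting material charged
- part of the starting material charged that has reacted at 25 min

**First minutes.** The reagent is the limiting reagent, so the charges allow 70.0% of target. Once across, its half-life by the coupling step alone, with the other concentrations as charged, is 1.8 min. I give starting material a mid-run value of 0.325 M, halfway to where the reagent's charge would take it. Call τ the mean life of a reagent unit. It takes 4.85 min to cross and 10.3 min to react, visits back to the second phase counted, so τ = 15.1 min. I let conversion climb toward the cap on this time, which gives an estimate of 56.6%.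

**Middle.** Each step taken alone and both ways together, reaction-phase target relaxes against its isomer with a half-life of 1.50 min and against the second phase with one of 3.03 min. Because both are shorter than the 7.2 min half-life of reaction-phase target by decomposition alone, I treat reaction-phase target, the isomer of the product and the product in the second phase as one pool at its equilibrium shares, and decomposition as a correction to it. The share of the pool standing as reaction-phase target is f = 0.244. The pool's loss constant, decomposition's constant times f, is κ = 0.0234 min⁻¹.

**End.** By my reckoning, a pool fed on τ and drained on κ holds 39.6% at the asked time. Reaction-phase target and the product in the second phase are 0.659 of that, so I expect 26.1%.

The forecast gives 22% and 55%, reasoning that “transfer-limited consumption slows sharply”. Its yield stands below mine.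

The flask gives 22.5% and 56.2%, so the forecast holds on both, and my yield stands above the flask. In this flask at 25.0 min, the reaction-phase share of the pool reads 0.249 against f of 0.244, while the share at 12.5 min reads 0.317. For the neighbouring flask read at 1.0 h, the same τ and κ give 68.7% converted and 16.2% yield. That neighbouring flask gives 67.3% converted and 15.5% yield.

All constants are assumed; the flask was simulated.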